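**Retrosynthetic overview**

1. Numbering (spiro[5.5]undecane): ring A = C1 (=CH2), C2, C3 (OH), C4 (Br), C5 (CMe2), C6 (spiro); ring B = C6, C7, C8 (Cl), C9 (CH3, OH), C10, C11.
2. Ring A is the dimedone ring: C5 and the 1,3-oxygen pattern at C1/C3 come from dimedone. C4–Br, C1=CH2 and C3–OH are set last (γ-bromination, Peterson methylenation with hydrolysis, hydride reduction).
3. Ring B is cut at C7–C8 and C9–C10: C8–C9 is a two-carbon unit at the ketene oxidation level, delivered by Ph3P=C=C=O and inserted between the two arms of C6 by C-acylation and intramolecular Wittig closure.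
4. Enabling feature: the spiro carbon C6 carries a one-carbon arm (C7, a formyl group) and a two-carbon arm (C11–C10, malonate-activated) of unequal length. Ring B therefore closes to one cyclohexenone only (C7=C8–C9=O), which marks C8 for chlorine and C9 for methyl; 1,4-hydrosilylation/chlorination and methyl addition on the locked spiro chair then give the cis-chlorohydrin.
5. The stereocentre C6 is set before ring closure by an enantioselective Michael addition. Order of ring formation: ring A (from dimedone), then ring B (step 4).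

Key step: step 4

Remark: diethyl methylidenemalonate and Ph3P=C=C=O are taken as commercial reagents; the catalyst pseudoenantiomer in step 3 is the one that delivers the S-configured quaternary carbon.

Step 1
Reactants: 1 dimedone (5,5-dimethylcyclohexane-1,3-dione)
Product: 2 5,5-dimethyl-3-(2-methylpropoxy)cyclohex-2-en-1-one
Conditions: i-BuOH, p-TsOH (cat.), toluene, reflux, azeotropic removal of water
Reagents that add atoms: 2-methylpropan-1-ol CC(C)CO
Why: Acid-catalysed condensation of the cyclic 1,3-diketone with the alcohol should give the vinylogous ester (enol ether formation), which differentiates the two carbonyl groups of ring A; no stereocentre is formed.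

Step 2
Reactants: 2 5,5-dimethyl-3-(2-methylpropoxy)cyclohex-2-en-1-one
Product: 3 (6Z)-6-(hydroxymethylidene)-5,5-dimethyl-3-(2-methylpropoxy)cyclohex-2-en-1-one
Conditions: LiN(i-Pr)2, THF, −78 °C; HCO2Et, −78 to 0 °C; then 1 M HCl (pH 5)
Reagents that add atoms: ethyl formate CCOC=O
Why: Kinetic deprotonation of the vinylogous ester occurs at the α' carbon (the later spiro carbon C6), and crossed Claisen condensation of this enolate with ethyl formate should give the β-keto aldehyde, which rests as its hydrogen-bonded Z-enol; no stereocentre is formed.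

Step 3
Reactants: 3 (6Z)-6-(hydroxymethylidene)-5,5-dimethyl-3-(2-methylpropoxy)cyclohex-2-en-1-one; 4 diethyl methylidenemalonate
Product: 5 diethyl 2-{[(1S)-1-formyl-6,6-dimethyl-4-(2-methylpropoxy)-2-oxocyclohex-3-en-1-yl]methyl}propanedioate
Conditions: 9-amino(9-deoxy)epi-quinidine 3,5-bis(trifluoromethyl)phenyl squaramide (10 mol %), toluene, −40 °C
Reagents that add atoms: none
Why: Organocatalytic enantioselective Michael addition: the bifunctional amine–squaramide binds the acidic β-keto aldehyde as its enolate and the methylidenemalonate by hydrogen bonding, so that bond formation on one enolate face should set the quaternary stereocentre C6 as S (the quinine-derived pseudoenantiomer is taken if the sense of induction proves opposite).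

Step 4
Reactants: 5 diethyl 2-{[(1S)-1-formyl-6,6-dimethyl-4-(2-methylpropoxy)-2-oxocyclohex-3-en-1-yl]methyl}propanedioate; 6 (triphenylphosphoranylidene)ketene
Product: 8 diethyl (6R)-5,5-dimethyl-3-(2-methylpropoxy)-1,9-dioxospiro[5.5]undeca-2,7-diene-10,10-dicarboxylate, via acyl ylide 7 (not isolated)
Conditions: Ph3P=C=C=O, Et3N (10 mol %), toluene, 60 °C, then 110 °C
Reagents that add atoms: none
Why: Proposed new method: the acidic malonate C–H of 5 should protonate the ylide carbon of Ph3P=C=C=O (assisted by Et3N), and the malonate/ketenylphosphonium pair should collapse by C-acylation to the β-keto ylide 7 (bond C9–C10), which then closes ring B by intramolecular Wittig olefination of the non-enolisable aldehyde (bond C7–C8, formed as C7=C8; six-membered ring by 6-exo-trig attack of the ylide carbon on C=O, then loss of Ph3PO). The closest known reaction type is the domino addition of O–H, N–H and C–H acids to this cumulated ylide followed by intramolecular Wittig closure (butenolides, tetronates, macrolides); new here is a malonate carbon nucleophile that closes a carbocycle. No stereocentre is created: C6 is carried through unchanged, C10 bears two identical ester groups, and the ring enforces the cis geometry of C7=C8. The step needs C- rather than O-acylation, expected for the soft malonate carbon, and acylation before olefination, which is secured because the cumulated ylide itself does not olefinate aldehydes whereas the acyl ylide does, and because the vinylogous ester carbonyl C1 is inert to stabilised ylides. The unequal arms on C6 place the new carbonyl at C9 and the alkene at C7=C8 without ambiguity, which later distinguishes C8 from C10.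

Step 5
Reactants: 8 diethyl (6R)-5,5-dimethyl-3-(2-methylpropoxy)-1,9-dioxospiro[5.5]undeca-2,7-diene-10,10-dicarboxylate
Product: 9 (6R)-5,5-dimethyl-3-(2-methylpropoxy)spiro[5.5]undeca-2,7-diene-1,9-dione
Conditions: LiCl, H2O, DMSO, 150 °C
Reagents that add atoms: none
Why: Double Krapcho dealkoxycarbonylation (SN2 attack of chloride on the ethyl groups, loss of CO2, protonation of the enolates) should remove both activating ester groups from C10 under neutral conditions, which avoids retro-Claisen opening of the β-keto diester; the spiro centre is not touched.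

Step 6
Reactants: 9 (6R)-5,5-dimethyl-3-(2-methylpropoxy)spiro[5.5]undeca-2,7-diene-1,9-dione
Product: 11 (6R,8S)-8-chloro-5,5-dimethyl-3-(2-methylpropoxy)spiro[5.5]undec-2-ene-1,9-dione, via triethylsilyl enol ether 10 (not isolated)
Conditions: Et3SiH, RhCl(PPh3)3 (2 mol %), toluene, 50 °C; then NCS (1.0 equiv), THF, −78 to 0 °C
Reagents that add atoms: N-chlorosuccinimide O=C1CCC(=O)N1Cl
Why: Rhodium-catalysed 1,4-hydrosilylation of the enone (the vinylogous ester is inert) should fix the enol ether double bond at C8=C9, and chlorination of this far more nucleophilic silyl enol ether with NCS should occur anti to the axial C1 substituent of the spiro carbon (ring B is locked with the CMe2 carbon C5 equatorial), which places chlorine equatorial and cis to C5 (8S), also the more stable epimer of this enolisable centre.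

Step 7
Reactants: 11 (6R,8S)-8-chloro-5,5-dimethyl-3-(2-methylpropoxy)spiro[5.5]undec-2-ene-1,9-dione
Product: 12 (6R,8S,9R)-8-chloro-9-hydroxy-5,5,9-trimethyl-3-(2-methylpropoxy)spiro[5.5]undec-2-en-1-one
Conditions: MeTi(OiPr)3, THF, −40 to 0 °C
Reagents that add atoms: methyltitanium triisopropoxide C[Ti](OC(C)C)(OC(C)C)OC(C)C
Why: Chemoselective 1,2-addition of the non-basic methyltitanium reagent to the ketone (the vinylogous ester carbonyl does not react) should take the equatorial trajectory on the locked chair, as is usual for this bulky reagent and for methyl additions to 2-chlorocyclohexanones, giving the axial tertiary hydroxyl cis to the equatorial chlorine (9R).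

Step 8
Reactants: 12 (6R,8S,9R)-8-chloro-9-hydroxy-5,5,9-trimethyl-3-(2-methylpropoxy)spiro[5.5]undec-2-en-1-one
Product: 14 (4S,6R,8S,9R)-4-bromo-8-chloro-5,5,9-trimethyl-3-(2-methylpropoxy)-9-[(trimethylsilyl)oxy]spiro[5.5]undec-2-en-1-one, via bis-silyl dienol ether 13 (not isolated)
Conditions: Me3SiOTf, Et3N, CH2Cl2, 0 °C; then NBS (1.0 equiv), THF, −78 °C
Reagents that add atoms: trimethylsilyl trifluoromethanesulfonate C[Si](C)(C)OS(=O)(=O)C(F)(F)F; N-bromosuccinimide O=C1CCC(=O)N1Br
Why: Soft enolisation can only remove a γ hydrogen at C4 because C6 is quaternary, giving the 1-silyloxy-3-alkoxy diene 13 (the tertiary alcohol is silylated at the same time), and NBS should attack its terminus C4, where both oxygen donors reinforce each other (vinylogous α-bromination of a dienol silyl ether), anti to the pseudoaxial C11 arm of the spiro carbon to give the 4S bromide; this centre remains adjustable by enolisation at the stage of 16.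

Step 9
Reactants: 14 (4S,6R,8S,9R)-4-bromo-8-chloro-5,5,9-trimethyl-3-(2-methylpropoxy)-9-[(trimethylsilyl)oxy]spiro[5.5]undec-2-en-1-one
Product: 16 (4S,6S,8S,9R)-4-bromo-8-chloro-9-hydroxy-5,5,9-trimethyl-1-methylidenespiro[5.5]undecan-3-one, via β-hydroxysilane 15 (not isolated)
Conditions: Me3SiCH2Li, CeCl3, THF, −78 °C; then 1 M HCl, THF, 0 °C
Reagents that add atoms: (trimethylsilyl)methyllithium [Li]C[Si](C)(C)C; water O
Why: 1,2-Addition of the weakly basic organocerium reagent to the hindered vinylogous ester carbonyl, acid-induced Peterson elimination to the 1-methylidene dienol ether, kinetic protonation at C2 during enol ether hydrolysis and cleavage of the silyl ether should give the β,γ-unsaturated ketone with the exocyclic alkene (Peterson olefination combined with a Stork–Danheiser-type hydrolysis); no new stereocentre is formed and C4 can settle as the equatorial bromide.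

Step 10
Reactants: 16 (4S,6S,8S,9R)-4-bromo-8-chloro-9-hydroxy-5,5,9-trimethyl-1-methylidenespiro[5.5]undecan-3-one
Product: 17 (3R,4S,6S,8S,9R)-4-bromo-8-chloro-5,5,9-trimethyl-1-methylidenespiro[5.5]undecane-3,9-diol
Conditions: i-Bu2AlH, CH2Cl2, −78 °C
Reagents that add atoms: none
Why: Substrate-controlled hydride reduction: i-Bu2AlH should attack the ketone from the equatorial side, because the axial trajectory is blocked by the axial methyl group at C5, giving the axial hydroxyl cis to the equatorial bromine (3R) and thereby the target.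

**Compound list**

1 | dimedone (5,5-dimethylcyclohexane-1,3-dione) | O=C1CC(=O)CC(C)(C)C1 | starting material
2 | 5,5-dimethyl-3-(2-methylpropoxy)cyclohex-2-en-1-one | O=C1C=C(OCC(C)C)CC(C)(C)C1 | intermediate
3 | (6Z)-6-(hydroxymethylidene)-5,5-dimethyl-3-(2-methylpropoxy)cyclohex-2-en-1-one (enol of the 6-formyl ketone) | O/C=C1\C(=O)C=C(OCC(C)C)CC1(C)C | intermediate
4 | diethyl methylidenemalonate | C=C(C(=O)OCC)C(=O)OCC | starting material
5 | diethyl 2-{[(1S)-1-formyl-6,6-dimethyl-4-(2-methylpropoxy)-2-oxocyclohex-3-en-1-yl]methyl}propanedioate | O=C1C=C(OCC(C)C)CC(C)(C)[C@]1(C=O)CC(C(=O)OCC)C(=O)OCC | intermediate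
6 | (triphenylphosphoranylidene)ketene | O=C=C=P(c1ccccc1)(c1ccccc1)c1ccccc1 | starting material
7 | diethyl 2-{[(1S)-1-formyl-6,6-dimethyl-4-(2-methylpropoxy)-2-oxocyclohex-3-en-1-yl]methyl}-2-[(triphenylphosphoranylidene)acetyl]propanedioate | O=C1C=C(OCC(C)C)CC(C)(C)[C@]1(C=O)CC(C(=O)OCC)(C(=O)OCC)C(=O)C=P(c1ccccc1)(c1ccccc1)c1ccccc1 | intermediate
8 | diethyl (6R)-5,5-dimethyl-3-(2-methylpropoxy)-1,9-dioxospiro[5.5]undeca-2,7-diene-10,10-dicarboxylate | O=C1C=C(OCC(C)C)CC(C)(C)[C@]12CC(C(=O)OCC)(C(=O)OCC)C(=O)C=C2 | intermediate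
9 | (6R)-5,5-dimethyl-3-(2-methylpropoxy)spiro[5.5]undeca-2,7-diene-1,9-dione | O=C1C=C(OCC(C)C)CC(C)(C)[C@]12CCC(=O)C=C2 | intermediate
10 | (6R)-5,5-dimethyl-3-(2-methylpropoxy)-9-[(triethylsilyl)oxy]spiro[5.5]undeca-2,8-dien-1-one | O=C1C=C(OCC(C)C)CC(C)(C)[C@]12CCC(O[Si](CC)(CC)CC)=CC2 | intermediate
11 | (6R,8S)-8-chloro-5,5-dimethyl-3-(2-methylpropoxy)spiro[5.5]undec-2-ene-1,9-dione | O=C1C=C(OCC(C)C)CC(C)(C)[C@]12CCC(=O)[C@@H](Cl)C2 | intermediate
12 | (6R,8S,9R)-8-chloro-9-hydroxy-5,5,9-trimethyl-3-(2-methylpropoxy)spiro[5.5]undec-2-en-1-one | O=C1C=C(OCC(C)C)CC(C)(C)[C@]12CC[C@@](C)(O)[C@@H](Cl)C2 | intermediate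
13 | (6R,8S,9R)-8-chloro-5,5,9-trimethyl-3-(2-methylpropoxy)-1,9-bis[(trimethylsilyl)oxy]spiro[5.5]undeca-1,3-diene | C[Si](C)(C)OC1=CC(OCC(C)C)=CC(C)(C)[C@]12CC[C@@](C)(O[Si](C)(C)C)[C@@H](Cl)C2 | intermediate
14 | (4S,6R,8S,9R)-4-bromo-8-chloro-5,5,9-trimethyl-3-(2-methylpropoxy)-9-[(trimethylsilyl)oxy]spiro[5.5]undec-2-en-1-one | O=C1C=C(OCC(C)C)[C@@H](Br)C(C)(C)[C@]12CC[C@@](C)(O[Si](C)(C)C)[C@@H](Cl)C2 | intermediate
15 | (4S,6R,8S,9R)-4-bromo-8-chloro-5,5,9-trimethyl-3-(2-methylpropoxy)-1-[(trimethylsilyl)methyl]-9-[(trimethylsilyl)oxy]spiro[5.5]undec-2-en-1-ol (either configuration at C1) | C[Si](C)(C)CC1(O)C=C(OCC(C)C)[C@@H](Br)C(C)(C)[C@]12CC[C@@](C)(O[Si](C)(C)C)[C@@H](Cl)C2 | intermediate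
16 | (4S,6S,8S,9R)-4-bromo-8-chloro-9-hydroxy-5,5,9-trimethyl-1-methylidenespiro[5.5]undecan-3-one | C=C1CC(=O)[C@@H](Br)C(C)(C)[C@]12CC[C@@](C)(O)[C@@H](Cl)C2 | intermediate
17 | (3R,4S,6S,8S,9R)-4-bromo-8-chloro-5,5,9-trimethyl-1-methylidenespiro[5.5]undecane-3,9-diol | C=C1C[C@@H](O)[C@@H](Br)C(C)(C)[C@]12CC[C@@](C)(O)[C@@H](Cl)C2 | target

Total step count: 10. Longest linear sequence: 10 steps (1 to 17).

**Steps most likely to fail**

Step 4 (Proposed new method). The hindered malonate carbon may be acylated slowly or through oxygen, and the stabilised ylide may fail to close onto the congested aldehyde. Fallback with known chemistry, from 5: C-acylation of the magnesium enolate with (diethoxyphosphoryl)acetyl chloride (MgCl2, Et3N, MeCN, 0 °C) should give the β-keto phosphonate diethyl 2-[(diethoxyphosphoryl)acetyl]-2-{[(1S)-1-formyl-6,6-dimethyl-4-(2-methylpropoxy)-2-oxocyclohex-3-en-1-yl]methyl}propanedioate F1. Intramolecular Horner–Wadsworth–Emmons olefination (LiCl, i-Pr2NEt, MeCN, 25 °C) then forms the same two bonds in two operations and rejoins the route at 8.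

Step 8. NBS may attack the α carbon C2 instead of the γ carbon C4, or bromine delivery may show poor facial selectivity relative to the spiro centre, since the two arms of C6 differ only remotely. Fallback, from 12: a Stork–Danheiser sequence (MeLi, CeCl3, THF, −78 °C; then aqueous HCl) should give the conjugated enone (6R,8S,9R)-8-chloro-9-hydroxy-1,5,5,9-tetramethylspiro[5.5]undec-1-en-3-one F2. Kinetic enolisation at the α' carbon (LiN(i-Pr)2, Me3SiCl, THF, −78 °C) and bromination of the cross-conjugated silyl dienol ether with NBS should give the α'-bromo enone (4S,6S,8S,9R)-4-bromo-8-chloro-1,5,5,9-tetramethyl-9-[(trimethylsilyl)oxy]spiro[5.5]undec-1-en-3-one F3. Soft enolisation (Me3SiOTf, Et3N) then gives the linear dienol ether (4S,6S,8S,9R)-4-bromo-8-chloro-5,5,9-trimethyl-1-methylidene-3,9-bis[(trimethylsilyl)oxy]spiro[5.5]undec-2-ene F4, and kinetic protonation at C2 (aqueous AcOH, THF, 0 °C) moves the alkene to the exocyclic position and rejoins the route at 16.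

Step 3. Uncatalysed background addition at the hindered carbon may erode the enantioselectivity, and the formyl group may be lost by retro-Claisen cleavage. Fallback, from 3: Et3N-catalysed Michael addition without chiral catalyst should give the racemic adduct diethyl 2-{[1-formyl-6,6-dimethyl-4-(2-methylpropoxy)-2-oxocyclohex-3-en-1-yl]methyl}propanedioate F5. Resolution by preparative chromatography on a chiral stationary phase then supplies the S enantiomer and rejoins the route at 5.

**Further compounds**

F1 | step 4 | diethyl 2-[(diethoxyphosphoryl)acetyl]-2-{[(1S)-1-formyl-6,6-dimethyl-4-(2-methylpropoxy)-2-oxocyclohex-3-en-1-yl]methyl}propanedioate | O=C1C=C(OCC(C)C)CC(C)(C)[C@]1(C=O)CC(C(=O)OCC)(C(=O)OCC)C(=O)CP(=O)(OCC)OCC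
F2 | step 8 | (6R,8S,9R)-8-chloro-9-hydroxy-1,5,5,9-tetramethylspiro[5.5]undec-1-en-3-one | CC1=CC(=O)CC(C)(C)[C@]12CC[C@@](C)(O)[C@@H](Cl)C2
F3 | step 8 | (4S,6S,8S,9R)-4-bromo-8-chloro-1,5,5,9-tetramethyl-9-[(trimethylsilyl)oxy]spiro[5.5]undec-1-en-3-one | CC1=CC(=O)[C@@H](Br)C(C)(C)[C@]12CC[C@@](C)(O[Si](C)(C)C)[C@@H](Cl)C2
F4 | step 8 | (4S,6S,8S,9R)-4-bromo-8-chloro-5,5,9-trimethyl-1-methylidene-3,9-bis[(trimethylsilyl)oxy]spiro[5.5]undec-2-ene | C=C1C=C(O[Si](C)(C)C)[C@@H](Br)C(C)(C)[C@]12CC[C@@](C)(O[Si](C)(C)C)[C@@H](Cl)C2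
F5 | step 3 | diethyl 2-{[1-formyl-6,6-dimethyl-4-(2-methylpropoxy)-2-oxocyclohex-3-en-1-yl]methyl}propanedioate (racemate) | O=C1C=C(OCC(C)C)CC(C)(C)C1(C=O)CC(C(=O)OCC)C(=O)OCC
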